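Retrosynthesis (chromone numbering O1, C2–C4, C4a, C5–C8, C8a; ring D C1′–C6′ with C1′ on C3 and the furan oxygen O2′ on C2′): ring C is cut at C4–C4a and O1–C2, ring A at C7–C8 and C4a–C8a (C6–C7 is re-formed in the same event), and the ring D furan at C3–C1′ and C2–O2′.
Enabling feature: ring A is a fully substituted phloroglucinol whose three oxygens are all different (O5 inside the dihydropyran, O7 a free hydroxyl, O1 inside the pyranone), with prenyl on C8 between O7 and O1 and the pyran CH2 on C6. A cyclobutenone/siloxyalkyne benzannulation sets this pattern by connectivity alone and delivers O7 free and O1 silylated.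
Forward order: a dihydropyran-fused 3-alkoxycyclobutenone and a prenyl siloxyalkyne close ring A, and a protecting-group swap then frees O1. Ring D is grown as a benzofuran on a chroman-5,8-quinone. The halves are joined by O1–C2 ether formation, ring C is closed by anionic acylation at C4a, and two acetals are removed.
Stereochemistry: the target has no stereocentre and no stereogenic alkene. The one stereocentre carried (ring-fusion carbon of the cyclobutenone, racemic) is erased on aromatisation.

Key step: step 7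

Remark: racemic intermediates are drawn as one enantiomer; 2,5-dimethoxyphenol, ethoxyacetylene (hexane solution) and ethyl (E)-3-(dimethylamino)prop-2-enoate are taken as purchasable.

**Ring A precursor (steps 1–4)**

Step 1
Reactants: 1 glutaric anhydride
Product: 3 6,6-dimethyltetrahydro-2H-pyran-2-one, via 5-hydroxy-5-methylhexanoic acid 2 (not isolated)
Conditions: MeMgBr (2.5 equiv), THF, −20 → 25 °C; 2 M HCl; p-TsOH (cat.), CH2Cl2, 25 °C
Reagents that add atoms: methylmagnesium bromide, C[Mg]Br
Why: Double Grignard addition to a cyclic anhydride, in which the first MeMgBr opens the ring to a keto carboxylate and the second adds only to the ketone, gives the tertiary δ-hydroxy acid, which lactonises under acid.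

Step 2
Reactants: 3 6,6-dimethyltetrahydro-2H-pyran-2-one
Product: 6 5-methyl-5-(triethylsilyloxy)hexanoic acid, via potassium 5-hydroxy-5-methylhexanoate 4 (not isolated), via bis-triethylsilyl derivative 5 (not isolated)
Conditions: KOH (1.0 equiv), MeOH/H2O, 25 °C, evaporate to dryness; Et3SiOTf (2.3 equiv), 2,6-lutidine, CH2Cl2, 0 °C; THF/H2O (pH 7 buffer), 25 °C
Reagents that add atoms: potassium hydroxide, [K+].[OH-]; triethylsilyl trifluoromethanesulfonate, CC[Si](CC)(CC)OS(=O)(=O)C(F)(F)F
Why: Saponification, exhaustive silylation and selective hydrolysis of the much more labile silyl ester (standard protecting-group chemistry) leave a tertiary silyl ether that blocks relactonisation when the acid is activated.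

Step 3
Reactants: 6 5-methyl-5-(triethylsilyloxy)hexanoic acid; 7 ethoxyacetylene
Product: 10 3-ethoxy-4-[3-methyl-3-(triethylsilyloxy)butyl]cyclobut-2-en-1-one (racemic), via acid chloride 8 (not isolated), via alkylketene 9 (not isolated)
Conditions: 1-chloro-N,N,2-trimethylprop-1-en-1-amine, CH2Cl2, 0 °C; then slow addition to 7 (3 equiv), Et3N, Et2O, 25 °C
Reagents that add atoms: none
Why: The α-chloroenamine forms the acid chloride without HCl so the silyl ether survives, Et3N dehydrochlorination gives the aldoketene, and its ketene–alkoxyalkyne (2+2) cycloaddition (ketene carbonyl carbon to the unsubstituted alkyne carbon) gives the 4-alkyl-3-ethoxycyclobutenone, whose new stereocentre is racemic and is erased in step 7.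

Step 4
Reactants: 10 3-ethoxy-4-[3-methyl-3-(triethylsilyloxy)butyl]cyclobut-2-en-1-one (racemic)
Product: 12 3,3-dimethyl-2-oxabicyclo[4.2.0]oct-1(8)-en-7-one (racemic), via desilylated hydroxy cyclobutenone 11 (not isolated)
Conditions: HF·pyridine, pyridine, THF, 0 °C; then pyridinium p-toluenesulfonate (10 mol %), benzene, 5 Å MS, 45 °C
Reagents that add atoms: none
Why: After Si–O cleavage the tertiary alcohol displaces ethanol from the vinylogous ester by acid-catalysed addition–elimination (vinylogous transesterification, six-membered ring, ethanol taken up by the sieves); closure through either oxygenated terminus gives the same bicycle, the stereocentre is untouched, and the 1,3-dione stage that would scramble the double-bond position is never reached.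

**Siloxyalkyne (steps 5–6)**

Step 5
Reactants: 13 4-methylpent-3-enoic acid
Product: 14 methyl 4-methylpent-3-enoate
Conditions: MeI, K2CO3, DMF, 25 °C
Reagents that add atoms: iodomethane, CI
Why: Carboxylate O-alkylation (SN2) under mild base avoids the acid-promoted lactonisation and alkene migration that a Fischer esterification of this β,γ-unsaturated acid would invite.

Step 6
Reactants: 14 methyl 4-methylpent-3-enoate
Product: 17 triisopropyl[(5-methylhex-4-en-1-yn-1-yl)oxy]silane, via lithium dibromo enolate 15 (not isolated), via lithium ynolate 16 (not isolated)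
Conditions: CH2Br2, lithium 2,2,6,6-tetramethylpiperidide (2.1 equiv), THF, −78 °C; n-BuLi, −78 → 25 °C; i-Pr3SiCl, −78 → 25 °C
Reagents that add atoms: dibromomethane, BrCBr; chlorotriisopropylsilane, CC(C)[Si](Cl)(C(C)C)C(C)C
Why: Kowalski ester homologation, in which LiCHBr2 adds to the ester, the dibromo ketone enolate 15 undergoes Br–Li exchange and 1,2-shift to ynolate 16, and the bulky silyl chloride traps 16 on oxygen to give the silyl ynol ether.

**Ring A (steps 7–9)**

Step 7
Reactants: 12 3,3-dimethyl-2-oxabicyclo[4.2.0]oct-1(8)-en-7-one (racemic); 17 triisopropyl[(5-methylhex-4-en-1-yn-1-yl)oxy]silane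
Product: 22 2,2-dimethyl-6-(3-methylbut-2-en-1-yl)-7-(triisopropylsilyloxy)chroman-5-ol, via vinylketene 18 (not isolated), via 4-vinylcyclobutenone 19 (not isolated), via dienylketene 20 (not isolated), via cyclohexadienone 21 (not isolated)
Conditions: 17 (1.3 equiv), PhMe (degassed), 80 °C then 110 °C, sealed tube
Reagents that add atoms: none
Why: Heating cleaves the C(=O)–C(sp3) bond of 12 by 4π electrocyclic opening, the ring fusion forcing the ring CH2 to rotate outward so that vinylketene 18 carries its new double bond inside the dihydropyran; 18 then adds 17 in a ketene–alkyne (2+2) cycloaddition that forms C7–C8 and C4a–C8a, and 19 reopens to dienylketene 20. Ring A closes by thermal 6π electrocyclisation of 20, which re-forms the C6–C7 bond broken at the start, and dienone 21 tautomerises to phenol 22. The closest known reaction is the Danheiser benzannulation of cyclobutenones with trialkylsiloxyalkynes, which gives resorcinol monosilyl ethers. No stereocentre is created that survives, since the ring-fusion carbon of 12 and the sp3 carbons of 19 and 21 all become aromatic. The step needs one regiochemical outcome in the (2+2) event, and the polarisation of the siloxyalkyne (its nucleophilic carbon is the one bearing the prenyl chain, which attacks the ketene carbonyl carbon) secures it, so prenyl ends on C8 between the free O7–H and the silylated O1. Chemoselectivity for the ynol ether over the prenyl alkene follows from the much higher nucleophilicity of the former.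

Step 8
Reactants: 22 2,2-dimethyl-6-(3-methylbut-2-en-1-yl)-7-(triisopropylsilyloxy)chroman-5-ol
Product: 23 triisopropyl{[5-(methoxymethoxy)-2,2-dimethyl-6-(3-methylbut-2-en-1-yl)chroman-7-yl]oxy}silane
Conditions: MOMCl, i-Pr2NEt, Bu4NI (cat.), CH2Cl2, 0 → 40 °C
Reagents that add atoms: chloromethyl methyl ether, COCCl
Why: Williamson-type O-alkylation of the hindered O7 phenol with the small, reactive chloromethyl ether gives an acetal that withstands fluoride, copper catalysis and lithium amides.

Step 9
Reactants: 23 triisopropyl{[5-(methoxymethoxy)-2,2-dimethyl-6-(3-methylbut-2-en-1-yl)chroman-7-yl]oxy}silane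
Product: 24 5-(methoxymethoxy)-2,2-dimethyl-6-(3-methylbut-2-en-1-yl)chroman-7-ol
Conditions: Bu4NF, THF, 0 °C
Reagents that add atoms: none
Why: Fluoride-induced Si–O cleavage of the aryl silyl ether frees O1–H while the acetal on O7 and the prenyl group are inert.

**Ring D (steps 10–17)**

Step 10
Reactants: 25 2,5-dimethoxyphenol
Product: 26 1,4-dimethoxy-2-(methoxymethoxy)benzene
Conditions: MOMCl, i-Pr2NEt, CH2Cl2, 0 → 25 °C
Reagents that add atoms: chloromethyl methyl ether, COCCl
Why: Phenol O-alkylation installs a strong ortho-directing group for the metalation that follows.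

Step 11
Reactants: 26 1,4-dimethoxy-2-(methoxymethoxy)benzene
Product: 28 1,4-dimethoxy-2-(methoxymethoxy)-3-(3-methylbut-2-en-1-yl)benzene, via aryllithium 27 (not isolated)
Conditions: n-BuLi, TMEDA, THF, 0 °C; CuBr·SMe2 (0.2 equiv), prenyl bromide, −78 → 0 °C
Reagents that add atoms: 1-bromo-3-methylbut-2-ene, CC(C)=CCBr
Why: Directed ortho-metalation takes place at the one position flanked by OMOM and OMe, and copper-mediated SN2 allylation of the aryllithium with prenyl bromide installs the future pyran carbons between two oxygens.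

Step 12
Reactants: 28 1,4-dimethoxy-2-(methoxymethoxy)-3-(3-methylbut-2-en-1-yl)benzene
Product: 30 5,8-dimethoxy-2,2-dimethylchroman, via prenylphenol 29 (not isolated)
Conditions: p-TsOH·H2O (20 mol %), MeOH, 60 °C; then PhMe, 90 °C
Reagents that add atoms: none
Why: Acidic methanolysis of the acetal frees the single phenol, which adds to the prenyl alkene in Markovnikov fashion (acid-catalysed hydroalkoxylation through the tertiary cation) to give the 2,2-dimethylchroman.

Step 13
Reactants: 30 5,8-dimethoxy-2,2-dimethylchroman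
Product: 31 2,2-dimethyl-3,4-dihydro-2H-chromene-5,8-dione
Conditions: (NH4)2Ce(NO3)6 (2.5 equiv), MeCN/H2O, 0 °C
Reagents that add atoms: water, O
Why: Oxidative demethylation of the para-dimethoxyarene gives the p-quinone, the ring ether oxygen remaining as the 2-alkoxy substituent that polarises the quinone for step 14.

Step 14
Reactants: 31 2,2-dimethyl-3,4-dihydro-2H-chromene-5,8-dione; 32 ethyl (E)-3-(dimethylamino)prop-2-enoate
Product: 35 ethyl 5-hydroxy-6,7-(2,2-dimethyldihydropyrano)benzofuran-3-carboxylate (pyran O on C6; CH2 on C7), via hydroquinone adduct 33 (not isolated), via aminodihydrobenzofuran 34 (not isolated)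
Conditions: AcOH, 25 → 45 °C
Reagents that add atoms: none
Why: Nenitzescu-type benzofuran synthesis, in which the enamine carbon adds to C6 of the quinone (β to the C8 carbonyl, the one not deactivated as a vinylogous ester by the ring oxygen), the C5 hydroxyl of the resulting hydroquinone closes onto the iminium carbon and loss of Me2NH aromatises the furan, so that the remaining hydroxyl sits next to the pyran oxygen as O5′ requires.

Step 15
Reactants: 35 ethyl 5-hydroxy-6,7-(2,2-dimethyldihydropyrano)benzofuran-3-carboxylate (pyran O on C6; CH2 on C7)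
Product: 36 N,N-diethyl-5-hydroxy-6,7-(2,2-dimethyldihydropyrano)benzofuran-3-carboxamide (pyran O on C6; CH2 on C7)
Conditions: Me3Al (3.5 equiv), Et2NH (3.5 equiv), PhMe, 0 → 90 °C
Reagents that add atoms: diethylamine, CCNCC
Why: Aluminium amide aminolysis of the ester (Weinreb amidation with Me2AlNEt2, the phenol being carried as its aluminium phenoxide) gives the tertiary amide that later serves as metalation director and acyl donor.

Step 16
Reactants: 36 N,N-diethyl-5-hydroxy-6,7-(2,2-dimethyldihydropyrano)benzofuran-3-carboxamide (pyran O on C6; CH2 on C7)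
Product: 37 N,N-diethyl-5-(methoxymethoxy)-6,7-(2,2-dimethyldihydropyrano)benzofuran-3-carboxamide (pyran O on C6; CH2 on C7)
Conditions: MOMCl, i-Pr2NEt, CH2Cl2, 0 → 25 °C
Reagents that add atoms: chloromethyl methyl ether, COCCl
Why: Phenol O-alkylation masks O5′ with the same acetal as O7 so that one final operation frees both.

Step 17
Reactants: 37 N,N-diethyl-5-(methoxymethoxy)-6,7-(2,2-dimethyldihydropyrano)benzofuran-3-carboxamide (pyran O on C6; CH2 on C7)
Product: 39 2-bromo-N,N-diethyl-5-(methoxymethoxy)-6,7-(2,2-dimethyldihydropyrano)benzofuran-3-carboxamide (pyran O on C6; CH2 on C7), via 2-lithiobenzofuran 38 (not isolated)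
Conditions: LiN(i-Pr)2, THF, −78 °C; BrCCl2CCl2Br, −78 → 0 °C
Reagents that add atoms: 1,2-dibromo-1,1,2,2-tetrachloroethane, BrC(Cl)(Cl)C(Cl)(Cl)Br
Why: Amide-directed deprotonation at C2, the most acidic position of the benzofuran, followed by electrophilic bromination of the 2-lithio species, gives the 2-bromide.

**Union and ring C (steps 18–20)**

Step 18
Reactants: 24 5-(methoxymethoxy)-2,2-dimethyl-6-(3-methylbut-2-en-1-yl)chroman-7-ol; 39 2-bromo-N,N-diethyl-5-(methoxymethoxy)-6,7-(2,2-dimethyldihydropyrano)benzofuran-3-carboxamide (pyran O on C6; CH2 on C7)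
Product: 40 N,N-diethyl-2-{[5-(methoxymethoxy)-2,2-dimethyl-6-(3-methylbut-2-en-1-yl)chroman-7-yl]oxy}-5-(methoxymethoxy)-6,7-(2,2-dimethyldihydropyrano)benzofuran-3-carboxamide
Conditions: CuI (10 mol %), picolinic acid (20 mol %), K3PO4, DMSO, 90 °C
Reagents that add atoms: none
Why: Ullmann-type copper-catalysed C–O coupling of the phenol with the heteroaryl bromide, helped by the neighbouring carboxamide and by the addition–elimination character of C2, forms the O1–C2 bond.

Step 19
Reactants: 40 N,N-diethyl-2-{[5-(methoxymethoxy)-2,2-dimethyl-6-(3-methylbut-2-en-1-yl)chroman-7-yl]oxy}-5-(methoxymethoxy)-6,7-(2,2-dimethyldihydropyrano)benzofuran-3-carboxamide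
Product: 42 O7,O5′-bis(methoxymethyl) ether of the target, via ring A aryllithium 41 (not isolated)
Conditions: LiN(i-Pr)2 (3 equiv), THF, −78 → 0 °C, then 25 °C if needed
Reagents that add atoms: none
Why: Directed remote metalation (the anionic Friedel–Crafts equivalent that converts 2-aryloxybenzamides into xanthones), in which the amide base reversibly removes the only ring A C–H, acidified by both flanking oxygens, and aryllithium 41 attacks the tertiary amide in a six-membered closure that expels LiNEt2 and forms the C4–C4a bond under conditions harmless to the prenyl group.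

Step 20
Reactants: 42 O7,O5′-bis(methoxymethyl) ether of the target
Product: 43 target CNP0081329.0 (7,5′-dihydroxy-8-prenyl coumaronochromone carrying two fused 2,2-dimethyldihydropyran rings)
Conditions: 3 M HCl (aq), MeOH, 40 °C
Reagents that add atoms: none
Why: Acid-catalysed acetal methanolysis removes both MOM groups under dilute, mildly warmed conditions of the kind routinely tolerated by ortho-prenylphenols.

**Compound list**

1 | glutaric anhydride | O=C1CCCC(=O)O1 | starting material
2 | 5-hydroxy-5-methylhexanoic acid | CC(C)(O)CCCC(=O)O | intermediate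
3 | 6,6-dimethyltetrahydro-2H-pyran-2-one | CC1(C)CCCC(=O)O1 | intermediate
4 | potassium 5-hydroxy-5-methylhexanoate | CC(C)(O)CCCC(=O)[O-].[K+] | intermediate
5 | triethylsilyl 5-methyl-5-(triethylsilyloxy)hexanoate | CC[Si](CC)(CC)OC(=O)CCCC(C)(C)O[Si](CC)(CC)CC | intermediate
6 | 5-methyl-5-(triethylsilyloxy)hexanoic acid | CC[Si](CC)(CC)OC(C)(C)CCCC(=O)O | intermediate
7 | ethoxyacetylene | CCOC#C | starting material
8 | 5-methyl-5-(triethylsilyloxy)hexanoyl chloride | CC[Si](CC)(CC)OC(C)(C)CCCC(=O)Cl | intermediate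
9 | 5-methyl-5-(triethylsilyloxy)hex-1-en-1-one (ketene) | CC[Si](CC)(CC)OC(C)(C)CCC=C=O | intermediate
10 | 3-ethoxy-4-[3-methyl-3-(triethylsilyloxy)butyl]cyclobut-2-en-1-one (racemic, one enantiomer drawn) | CCOC1=CC(=O)[C@@H]1CCC(C)(C)O[Si](CC)(CC)CC | intermediate
11 | 3-ethoxy-4-(3-hydroxy-3-methylbutyl)cyclobut-2-en-1-one (racemic, one enantiomer drawn) | CCOC1=CC(=O)[C@@H]1CCC(C)(C)O | intermediate
12 | 3,3-dimethyl-2-oxabicyclo[4.2.0]oct-1(8)-en-7-one (racemic, one enantiomer drawn) | O=C1C=C2OC(C)(C)CC[C@@H]12 | intermediate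
13 | 4-methylpent-3-enoic acid | CC(C)=CCC(=O)O | starting material
14 | methyl 4-methylpent-3-enoate | COC(=O)CC=C(C)C | intermediate
15 | lithium 1,1-dibromo-5-methylhexa-1,4-dien-2-olate | CC(C)=CCC(O[Li])=C(Br)Br | intermediate
16 | lithium 5-methylhex-4-en-1-yn-1-olate | CC(C)=CCC#CO[Li] | intermediate
17 | triisopropyl[(5-methylhex-4-en-1-yn-1-yl)oxy]silane | CC(C)=CCC#CO[Si](C(C)C)(C(C)C)C(C)C | intermediate
18 | 2,2-dimethyl-6-(2-oxoethenyl)-3,4-dihydro-2H-pyran (vinylketene) | O=C=CC1=CCCC(C)(C)O1 | intermediate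
19 | 4-(6,6-dimethyl-5,6-dihydro-4H-pyran-2-yl)-2-(3-methylbut-2-en-1-yl)-3-(triisopropylsilyloxy)cyclobut-2-en-1-one (racemic, one enantiomer drawn) | O=C1C(CC=C(C)C)=C(O[Si](C(C)C)(C(C)C)C(C)C)[C@H]1C1=CCCC(C)(C)O1 | intermediate
20 | 4-(6,6-dimethyl-5,6-dihydro-4H-pyran-2-yl)-2-(3-methylbut-2-en-1-yl)-3-(triisopropylsilyloxy)buta-1,3-dien-1-one (ketene carbon and pyranyl group cis) | O=C=C(CC=C(C)C)/C(O[Si](C(C)C)(C(C)C)C(C)C)=C\C1=CCCC(C)(C)O1 | intermediate
21 | 2,2-dimethyl-6-(3-methylbut-2-en-1-yl)-7-(triisopropylsilyloxy)-2,3,4,4a-tetrahydro-5H-chromen-5-one (racemic, one enantiomer drawn) | O=C1C(CC=C(C)C)=C(O[Si](C(C)C)(C(C)C)C(C)C)C=C2OC(C)(C)CC[C@@H]12 | intermediate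
22 | 2,2-dimethyl-6-(3-methylbut-2-en-1-yl)-7-(triisopropylsilyloxy)chroman-5-ol | CC(C)=CCc1c(O)c2CCC(C)(C)Oc2cc1O[Si](C(C)C)(C(C)C)C(C)C | intermediate
23 | triisopropyl{[5-(methoxymethoxy)-2,2-dimethyl-6-(3-methylbut-2-en-1-yl)chroman-7-yl]oxy}silane | CC(C)=CCc1c(OCOC)c2CCC(C)(C)Oc2cc1O[Si](C(C)C)(C(C)C)C(C)C | intermediate
24 | 5-(methoxymethoxy)-2,2-dimethyl-6-(3-methylbut-2-en-1-yl)chroman-7-ol | CC(C)=CCc1c(OCOC)c2CCC(C)(C)Oc2cc1O | intermediate
25 | 2,5-dimethoxyphenol | COc1ccc(OC)c(O)c1 | starting material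
26 | 1,4-dimethoxy-2-(methoxymethoxy)benzene | COCOc1cc(OC)ccc1OC | intermediate
27 | [3,6-dimethoxy-2-(methoxymethoxy)phenyl]lithium | COCOc1c([Li])c(OC)ccc1OC | intermediate
28 | 1,4-dimethoxy-2-(methoxymethoxy)-3-(3-methylbut-2-en-1-yl)benzene | COCOc1c(CC=C(C)C)c(OC)ccc1OC | intermediate
29 | 3,6-dimethoxy-2-(3-methylbut-2-en-1-yl)phenol | COc1ccc(OC)c(CC=C(C)C)c1O | intermediate
30 | 5,8-dimethoxy-2,2-dimethylchroman | COc1ccc(OC)c2OC(C)(C)CCc12 | intermediate
31 | 2,2-dimethyl-3,4-dihydro-2H-chromene-5,8-dione | CC1(C)CCC2=C(O1)C(=O)C=CC2=O | intermediate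
32 | ethyl (E)-3-(dimethylamino)prop-2-enoate | CCOC(=O)/C=C/N(C)C | starting material
33 | ethyl 2-(5,8-dihydroxy-2,2-dimethylchroman-6-yl)-3-(dimethylamino)prop-2-enoate | CCOC(=O)C(=CN(C)C)c1cc(O)c2OC(C)(C)CCc2c1O | intermediate
34 | ethyl 2-(dimethylamino)-5-hydroxy-6,7-(2,2-dimethyldihydropyrano)-2,3-dihydrobenzofuran-3-carboxylate (mixture of stereoisomers) | CCOC(=O)C1C(N(C)C)Oc2c1cc(O)c1OC(C)(C)CCc12 | intermediate
35 | ethyl 5-hydroxy-6,7-(2,2-dimethyldihydropyrano)benzofuran-3-carboxylate (pyran O on C6; CH2 on C7) | CCOC(=O)c1coc2c1cc(O)c1OC(C)(C)CCc12 | intermediate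
36 | N,N-diethyl-5-hydroxy-6,7-(2,2-dimethyldihydropyrano)benzofuran-3-carboxamide | CCN(CC)C(=O)c1coc2c1cc(O)c1OC(C)(C)CCc12 | intermediate
37 | N,N-diethyl-5-(methoxymethoxy)-6,7-(2,2-dimethyldihydropyrano)benzofuran-3-carboxamide | CCN(CC)C(=O)c1coc2c1cc(OCOC)c1OC(C)(C)CCc12 | intermediate
38 | 2-lithio derivative of 37 | CCN(CC)C(=O)c1c([Li])oc2c1cc(OCOC)c1OC(C)(C)CCc12 | intermediate
39 | 2-bromo-N,N-diethyl-5-(methoxymethoxy)-6,7-(2,2-dimethyldihydropyrano)benzofuran-3-carboxamide | CCN(CC)C(=O)c1c(Br)oc2c1cc(OCOC)c1OC(C)(C)CCc12 | intermediate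
40 | N,N-diethyl-2-{[5-(methoxymethoxy)-2,2-dimethyl-6-(3-methylbut-2-en-1-yl)chroman-7-yl]oxy}-5-(methoxymethoxy)-6,7-(2,2-dimethyldihydropyrano)benzofuran-3-carboxamide | CCN(CC)C(=O)c1c(Oc3cc4OC(C)(C)CCc4c(OCOC)c3CC=C(C)C)oc2c1cc(OCOC)c1OC(C)(C)CCc12 | intermediate
41 | derivative of 40 lithiated at C4a of ring A (between O1 and O5) | CCN(CC)C(=O)c1c(Oc3c([Li])c4OC(C)(C)CCc4c(OCOC)c3CC=C(C)C)oc2c1cc(OCOC)c1OC(C)(C)CCc12 | intermediate
42 | O7,O5′-bis(methoxymethyl) ether of the target | CC(C)=CCc1c(OCOC)c2c(c3c(=O)c4c(oc13)oc1c3c(c(OCOC)cc14)OC(C)(C)CC3)OC(C)(C)CC2 | intermediate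
43 | CNP0081329.0 (7,5′-dihydroxy-8-prenyl coumaronochromone with 2,2-dimethyldihydropyran rings fused at C5(O)–C6 and C4′(O)–C3′) | CC(C)=CCc1c(O)c2c(c3c(=O)c4c(oc13)oc1c3c(c(O)cc14)OC(C)(C)CC3)OC(C)(C)CC2 | target

**Step count and risks**

Total step count: 20. Longest linear sequence: 11 steps (25 → 43, steps 10–20).

Steps most likely to fail:

1. Step 7. The vinylogous-ester cyclobutenone may resist 4π opening until temperatures at which the siloxyalkyne isomerises to a silylketene, or the alkoxy-substituted vinylketene may dimerise or acylate the product phenol faster than it adds the alkyne. Acid-promoted hydrolysis of the cyclobutenone during the ring fusion of step 4 would have the same consequence. Fallback, setting out from lactone 3 and coming back at 22: the same vinylketene 18 is made at room temperature by a photochemical Wolff rearrangement. Lactone 3 is converted with KN(SiMe3)2 and (PhO)2P(O)Cl into 6,6-dimethyl-5,6-dihydro-4H-pyran-2-yl diphenyl phosphate F1. Stille coupling with tributyl(1-ethoxyvinyl)stannane (Pd(PPh3)4, LiCl, THF) gives 6-(1-ethoxyethenyl)-2,2-dimethyl-3,4-dihydro-2H-pyran F2, and mild aqueous acid unmasks 1-(6,6-dimethyl-5,6-dihydro-4H-pyran-2-yl)ethan-1-one F3. Trifluoroacetylation of its lithium enolate (LiN(SiMe3)2, CF3CO2CH2CF3) gives 1-(6,6-dimethyl-5,6-dihydro-4H-pyran-2-yl)-4,4,4-trifluorobutane-1,3-dione F4, and detrifluoroacetylative diazo transfer (MsN3, Et3N, H2O, MeCN) gives 2-diazo-1-(6,6-dimethyl-5,6-dihydro-4H-pyran-2-yl)ethan-1-one F5. Irradiation of F5 with 17 in CH2Cl2 at 25 °C, then warming to 80 °C, should pass through 18, 19, 20 and 21 and give 22. Steps 2 to 4 are then not needed.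

2. Step 19. The amide base may deprotonate the benzylic–allylic CH2 of the prenyl group or C4–H of ring D without productive cyclisation, or the aryloxy group may be lost from C2 by addition–elimination. Fallback, setting out from 24 and 39 and coming back at 43: the order is inverted, C4–C4a first by aryllithium–aldehyde addition and O1–C2 last by intramolecular displacement. Amide 39 is reduced with Cp2Zr(H)Cl to 2-bromo-5-(methoxymethoxy)-6,7-(2,2-dimethyldihydropyrano)benzofuran-3-carbaldehyde F6. Phenol 24 is capped with MOMCl to 5,7-bis(methoxymethoxy)-2,2-dimethyl-6-(3-methylbut-2-en-1-yl)chroman F7. Its only aromatic C–H, between OMOM and the ring oxygen, is lithiated with n-BuLi to [5,7-bis(methoxymethoxy)-2,2-dimethyl-6-(3-methylbut-2-en-1-yl)chroman-8-yl]lithium F8. Addition to F6 gives [2-bromo-5-(methoxymethoxy)-6,7-(2,2-dimethyldihydropyrano)benzofuran-3-yl][5,7-bis(methoxymethoxy)-2,2-dimethyl-6-(3-methylbut-2-en-1-yl)chroman-8-yl]methanol F9, and Dess–Martin oxidation gives the corresponding methanone F10. Dilute HCl in MeOH removes the three acetals to give [2-bromo-5-hydroxy-6,7-(2,2-dimethyldihydropyrano)benzofuran-3-yl][5,7-dihydroxy-2,2-dimethyl-6-(3-methylbut-2-en-1-yl)chroman-8-yl]methanone F11. K2CO3 in DMF then closes ring C by displacement of bromide from the 2-bromo-3-acylbenzofuran by the O1 phenoxide, giving 43 directly.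

3. Step 6. LiCHBr2 may deprotonate the doubly activated CH2 of the skipped enoate instead of adding to the carbonyl, and excess alkyllithium may move the alkene of the ynolate into conjugation. Fallback, setting out from 14 and coming back at 17: the ynolate is made by oxidation of an acetylide. Reduction of 14 with i-Bu2AlH (CH2Cl2, −78 °C) gives 4-methylpent-3-enal F12. Colvin homologation with lithiated Me3SiCHN2 gives 5-methylhex-4-en-1-yne F13. One equivalent of n-BuLi gives (5-methylhex-4-en-1-yn-1-yl)lithium F14, which is oxidised with t-BuOOLi (from t-BuOOH and LiN(SiMe3)2, THF, −78 → 0 °C) to ynolate 16. Silylation with i-Pr3SiOTf returns 17.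

Further compounds
F1 | step 7 | 6,6-dimethyl-5,6-dihydro-4H-pyran-2-yl diphenyl phosphate | CC1(C)CCC=C(OP(=O)(Oc2ccccc2)Oc2ccccc2)O1
F2 | step 7 | 6-(1-ethoxyethenyl)-2,2-dimethyl-3,4-dihydro-2H-pyran | CCOC(=C)C1=CCCC(C)(C)O1
F3 | step 7 | 1-(6,6-dimethyl-5,6-dihydro-4H-pyran-2-yl)ethan-1-one | CC(=O)C1=CCCC(C)(C)O1
F4 | step 7 | 1-(6,6-dimethyl-5,6-dihydro-4H-pyran-2-yl)-4,4,4-trifluorobutane-1,3-dione | O=C(CC(=O)C(F)(F)F)C1=CCCC(C)(C)O1
F5 | step 7 | 2-diazo-1-(6,6-dimethyl-5,6-dihydro-4H-pyran-2-yl)ethan-1-one | [N-]=[N+]=CC(=O)C1=CCCC(C)(C)O1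
F6 | step 19 | 2-bromo-5-(methoxymethoxy)-6,7-(2,2-dimethyldihydropyrano)benzofuran-3-carbaldehyde (pyran O on C6; CH2 on C7) | O=Cc1c(Br)oc2c1cc(OCOC)c1OC(C)(C)CCc12
F7 | step 19 | 5,7-bis(methoxymethoxy)-2,2-dimethyl-6-(3-methylbut-2-en-1-yl)chroman | CC(C)=CCc1c(OCOC)c2CCC(C)(C)Oc2cc1OCOC
F8 | step 19 | [5,7-bis(methoxymethoxy)-2,2-dimethyl-6-(3-methylbut-2-en-1-yl)chroman-8-yl]lithium | CC(C)=CCc1c(OCOC)c2CCC(C)(C)Oc2c([Li])c1OCOC
F9 | step 19 | [2-bromo-5-(methoxymethoxy)-6,7-(2,2-dimethyldihydropyrano)benzofuran-3-yl][5,7-bis(methoxymethoxy)-2,2-dimethyl-6-(3-methylbut-2-en-1-yl)chroman-8-yl]methanol (racemic, one enantiomer drawn) | CC(C)=CCc1c(OCOC)c2CCC(C)(C)Oc2c([C@H](O)c3c(Br)oc4c3cc(OCOC)c3OC(C)(C)CCc34)c1OCOC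
F10 | step 19 | [2-bromo-5-(methoxymethoxy)-6,7-(2,2-dimethyldihydropyrano)benzofuran-3-yl][5,7-bis(methoxymethoxy)-2,2-dimethyl-6-(3-methylbut-2-en-1-yl)chroman-8-yl]methanone | CC(C)=CCc1c(OCOC)c2CCC(C)(C)Oc2c(C(=O)c3c(Br)oc4c3cc(OCOC)c3OC(C)(C)CCc34)c1OCOC
F11 | step 19 | [2-bromo-5-hydroxy-6,7-(2,2-dimethyldihydropyrano)benzofuran-3-yl][5,7-dihydroxy-2,2-dimethyl-6-(3-methylbut-2-en-1-yl)chroman-8-yl]methanone | CC(C)=CCc1c(O)c2CCC(C)(C)Oc2c(C(=O)c3c(Br)oc4c3cc(O)c3OC(C)(C)CCc34)c1O
F12 | step 6 | 4-methylpent-3-enal | CC(C)=CCC=O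
F13 | step 6 | 5-methylhex-4-en-1-yne | CC(C)=CCC#C
F14 | step 6 | (5-methylhex-4-en-1-yn-1-yl)lithium | CC(C)=CCC#C[Li]
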